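**Retrosynthetic overview**
1. The plan rests on the (2E,4Z)-dienamide C1–C5 inside the 19-membered lactam ring (N, C1–C16, C21, C20), whose Z C4=C5 bond lies next to the C6 stereocentre. It is made as a ring alkyne and reduced syn afterwards; the quinone, the C7 carbamate and the C15 hydroxyl are unveiled last.
2. The macrolactam is opened at C4–C5 by ring-closing alkyne metathesis of a bis(methylalkyne) seco-anilide (C7 O-TES, C15 O-TBS, dimethoxyarene).
3. The seco-anilide comes from N-acylation of the C5–C21 aniline with (E)-2-methylhex-2-en-4-ynoic acid. C6/C7 come from syn-selective addition of a chiral allenylstannane to the C7 enal.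
4. The C7 enal comes from Wittig olefination (C8=C9), (Z)-crotylboration of the C11 α-methoxy aldehyde (C10/C11), enolate hydroxylation (C12), cross-metathesis homologation (C11–C13) and (Z)-crotylboration of 2,5-dimethoxy-3-nitrobenzaldehyde (C14/C15).
5. Ring order: the arene is bought, the 19-membered ring is the only ring closed (step 23), and the quinone is formed from the arene by oxidation at the end.

Key step: step 23

Remark: target numbering is used throughout (C1 amide carbonyl, C2–C15 ansa chain, C16–C21 ring carbons). Ar = 2,5-dimethoxy-3-nitrophenyl, TBS = tert-butyldimethylsilyl, TES = triethylsilyl, Ipc = isopinocampheyl. The antipode of the crotylborane is chosen from the known facial preference of Ipc2B-allyl reagents: the (+)-Ipc2BOMe-derived reagent attacks the aldehyde Re face.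

**Step 1**
Reactants: 1 2,5-dimethoxy-3-nitrobenzaldehyde
Product: 3 (1R,2S)-1-(2,5-dimethoxy-3-nitrophenyl)-2-methylbut-3-en-1-ol, via borinate ester 2 (not isolated)
Conditions: cis-but-2-ene, n-BuLi, KOtBu, THF, −78 to −45 °C; (+)-Ipc2BOMe [from (−)-α-pinene], −78 °C; BF3·OEt2; then 1, −78 °C; NaOH, H2O2
Reagents that add atoms: (Z)-but-2-en-1-ylbis(isopinocampheyl)borane, made in the flask from cis-but-2-ene (C/C=C\C), C/C=C\CB([C@H]1C[C@H]2C[C@@H]([C@@H]1C)C2(C)C)[C@H]1C[C@H]2C[C@@H]([C@@H]1C)C2(C)C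
Why: Brown asymmetric crotylboration passes through a closed chair transition state, so the Z-crotyl geometry gives the syn C14/C15 pair and the Ipc groups direct attack to the Re face (15R, 14S), while the nitro group is inert to the borane at −78 °C.

**Step 2**
Reactants: 3 (1R,2S)-1-Ar-2-methylbut-3-en-1-ol
Product: 4 tert-butyl{[(1R,2S)-1-Ar-2-methylbut-3-en-1-yl]oxy}dimethylsilane
Conditions: TBSOTf, 2,6-lutidine, CH2Cl2, 0 °C
Reagents that add atoms: tert-butyldimethylsilyl trifluoromethanesulfonate, CC(C)(C)[Si](C)(C)OS(=O)(=O)C(F)(F)F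
Why: Silylation of the hindered benzylic alcohol with the silyl triflate and a non-nucleophilic base gives the TBS ether that is meant to last until the final step.

**Step 3**
Reactants: 5 (S)-4-benzyloxazolidin-2-one; 6 acryloyl chloride
Product: 8 (S)-3-acryloyl-4-benzyloxazolidin-2-one, via lithium oxazolidinide 7 (not isolated)
Conditions: n-BuLi, THF, −78 °C; then 6, −78 to 0 °C
Reagents that add atoms: none
Why: N-acylation of the lithiated oxazolidinone with the acid chloride gives the acrylimide that carries the auxiliary needed for the later hydroxylation.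

**Step 4**
Reactants: 4 TBS ether; 8 (S)-3-acryloyl-4-benzyloxazolidin-2-one (3 equiv)
Product: 9 (S)-4-benzyl-3-[(2E,4S,5R)-5-(TBSO)-5-Ar-4-methylpent-2-enoyl]oxazolidin-2-one
Conditions: second-generation Hoveyda–Grubbs catalyst RuCl2(H2IMes)(=CH-C6H4-2-O-iPr) (5 mol %), CH2Cl2, 40 °C
Reagents that add atoms: none
Why: Olefin cross-metathesis between the monosubstituted alkene and the electron-poor acrylimide should favour the E cross-product because neither partner homodimerises quickly, and the ruthenium carbene tolerates the nitroarene and the silyl ether.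

**Step 5**
Reactants: 9 enimide
Product: 10 (S)-4-benzyl-3-[(4S,5R)-5-(TBSO)-5-Ar-4-methylpentanoyl]oxazolidin-2-one
Conditions: H2 (1 atm), RhCl(PPh3)3 (10 mol %), benzene/EtOH, rt
Reagents that add atoms: none
Why: Homogeneous hydrogenation with RhCl(PPh3)3 saturates the disubstituted C12=C13 alkene but does not reduce an aromatic nitro group, which is why Pd/C is avoided.

**Step 6**
Reactants: 10 saturated imide
Product: 12 (S)-4-benzyl-3-[(2S,4S,5R)-5-(TBSO)-5-Ar-2-hydroxy-4-methylpentanoyl]oxazolidin-2-one, via sodium enolate 11 (not isolated)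
Conditions: NaN(SiMe3)2, THF, −78 °C; 2-(benzenesulfonyl)-3-phenyloxaziridine; AcOH
Reagents that add atoms: 2-(benzenesulfonyl)-3-phenyloxaziridine, O=S(=O)(c1ccccc1)N1OC1c1ccccc1
Why: Evans enolate hydroxylation: the chelated (Z)-sodium enolate is oxidised by the Davis oxaziridine on the face away from the benzyl group of the (S)-auxiliary, which sets C12 as S.

**Step 7**
Reactants: 12 α-hydroxy imide
Product: 13 (S)-4-benzyl-3-[(2S,4S,5R)-5-(TBSO)-5-Ar-2-methoxy-4-methylpentanoyl]oxazolidin-2-one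
Conditions: Me3OBF4, 1,8-bis(dimethylamino)naphthalene, 4 Å MS, CH2Cl2, rt
Reagents that add atoms: trimethyloxonium tetrafluoroborate, C[O+](C)C.F[B-](F)(F)F
Why: O-methylation with Meerwein's salt and a hindered proton scavenger needs no alkoxide, so the α-stereocentre of the imide is not epimerised.

**Step 8**
Reactants: 13 α-methoxy imide
Product: 14 (2S,4S,5R)-5-(TBSO)-5-Ar-2-methoxy-4-methylpentan-1-ol
Conditions: LiBH4, MeOH (1 equiv), THF, 0 °C
Reagents that add atoms: none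
Why: Reductive cleavage of the N-acyloxazolidinone with LiBH4 gives the primary alcohol and returns the auxiliary, and the nitroarene and silyl ether are untouched at 0 °C.

**Step 9**
Reactants: 14 primary alcohol
Product: 15 (2S,4S,5R)-5-(TBSO)-5-Ar-2-methoxy-4-methylpentanal
Conditions: Dess–Martin periodinane, NaHCO3, CH2Cl2, rt; used at once
Reagents that add atoms: none
Why: Dess–Martin oxidation under buffered, non-basic conditions should give the α-methoxy aldehyde without epimerisation at C12.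

**Step 10**
Reactants: 15 α-methoxy aldehyde
Product: 17 (3S,4R,5S,7S,8R)-8-(TBSO)-8-Ar-5-methoxy-3,7-dimethyloct-1-en-4-ol, via borinate ester 16 (not isolated)
Conditions: cis-but-2-ene, n-BuLi, KOtBu, THF, −78 to −45 °C; (+)-Ipc2BOMe, −78 °C; BF3·OEt2; then 15, −78 °C; NaOH, H2O2
Reagents that add atoms: (Z)-but-2-en-1-ylbis(isopinocampheyl)borane, made in the flask from cis-but-2-ene (C/C=C\C), C/C=C\CB([C@H]1C[C@H]2C[C@@H]([C@@H]1C)C2(C)C)[C@H]1C[C@H]2C[C@@H]([C@@H]1C)C2(C)C
Why: Brown (Z)-crotylboration gives the syn C10/C11 pair through the closed transition state with Re-face attack (11R, 10S), and this is the matched case because the Felkin–Anh (Cornforth) preference of the α-methoxy aldehyde also leads to the 11,12-anti product.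

**Step 11**
Reactants: 17 homoallylic alcohol
Product: 18 tert-butyl{[(1R,2S,4S,5R,6S)-1-Ar-4,5-dimethoxy-2,6-dimethyloct-7-en-1-yl]oxy}dimethylsilane
Conditions: MeOTf, 2,6-di-tert-butylpyridine, CH2Cl2, rt
Reagents that add atoms: methyl trifluoromethanesulfonate, COS(=O)(=O)C(F)(F)F
Why: O-alkylation of the hindered secondary alcohol with methyl triflate and a hindered pyridine base avoids alkoxide formation and leaves the silyl ether and the nitroarene intact.

**Step 12**
Reactants: 18 terminal alkene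
Product: 20 (2R,3R,4S,6S,7R)-7-(TBSO)-7-Ar-3,4-dimethoxy-2,6-dimethylheptanal, via secondary ozonide 19 (not isolated)
Conditions: O3, CH2Cl2, −78 °C; PPh3, −78 °C to rt; used crude
Reagents that add atoms: ozone, [O-][O+]=O
Why: Ozonolysis cleaves the only alkene while the nitro-deactivated arene is spared, and reductive work-up gives the C9 aldehyde, which is carried on crude to avoid epimerisation at C10.

**Step 13**
Reactants: 20 C9 aldehyde; 21 2-(triphenyl-λ5-phosphanylidene)propanal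
Product: 22 (2E,4S,5R,6S,8S,9R)-9-(TBSO)-9-Ar-5,6-dimethoxy-2,4,8-trimethylnon-2-enal
Conditions: toluene, 90 °C
Reagents that add atoms: none
Why: Wittig olefination with the formyl-stabilised ylide gives the (E)-2-methyl enal directly (thermodynamic E preference of stabilised ylides), and the product enal is too unreactive to take up a second ylide.

**Step 14**
Reactants: 23 pent-3-yn-2-one
Product: 24 (S)-pent-3-yn-2-ol
Conditions: RuCl(p-cymene)[(S,S)-TsDPEN] (1 mol %), i-PrOH, rt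
Reagents that add atoms: none
Why: Noyori asymmetric transfer hydrogenation of the ynone with the (S,S)-TsDPEN ruthenium catalyst should give the (S)-propargylic alcohol.

**Step 15**
Reactants: 24 (S)-pent-3-yn-2-ol
Product: 25 (S)-pent-3-yn-2-yl methanesulfonate
Conditions: MsCl, Et3N, CH2Cl2, −78 to 0 °C
Reagents that add atoms: methanesulfonyl chloride, CS(=O)(=O)Cl
Why: Sulfonylation at oxygen leaves the configuration of the carbinol carbon unchanged.

**Step 16**
Reactants: 25 (S)-mesylate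
Product: 26 (M)-tributyl(penta-2,3-dien-2-yl)stannane
Conditions: Bu3SnH, LiN(iPr)2, THF, 0 °C; CuBr·SMe2, −78 °C; then 25, −78 °C
Reagents that add atoms: tributyltin hydride, CCCC[SnH](CCCC)CCCC
Why: Anti SN2′ displacement of the propargylic mesylate by the stannylcuprate transfers the central chirality to the allene axis and gives the (M)-allenylstannane.

**Step 17**
Reactants: 22 enal; 26 (M)-allenylstannane (1.5 equiv)
Product: 27 (4S,5R,6E,8S,9R,10S,12S,13R)-13-(TBSO)-13-Ar-9,10-dimethoxy-4,6,8,12-tetramethyltridec-6-en-2-yn-5-ol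
Conditions: BF3·OEt2, CH2Cl2, −78 °C; aq. NaHCO3
Reagents that add atoms: none
Why: Marshall propargylation: BF3-promoted SE2′ addition of the allenylstannane is anti to tin, so C6 (S) follows from the allene axis, and the open antiperiplanar transition state gives the syn C6/C7 relationship (7R) under reagent control.

**Step 18**
Reactants: 27 homopropargylic alcohol
Product: 28 triethylsilyl ether of 27 (C7 O-TES)
Conditions: TESOTf, 2,6-lutidine, CH2Cl2, −78 °C
Reagents that add atoms: triethylsilyl trifluoromethanesulfonate, CC[Si](CC)(CC)OS(=O)(=O)C(F)(F)F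
Why: Silylation with the silyl triflate gives the TES ether, which can later be removed in the presence of the TBS ether.

**Step 19**
Reactants: 28 nitroarene
Product: 29 aniline (NO2 of 28 reduced to NH2; chain unchanged)
Conditions: Zn dust (excess), NH4Cl, EtOH/H2O, rt to 40 °C; used at once
Reagents that add atoms: none
Why: Dissolving-metal reduction of the nitroarene with zinc and NH4Cl under near-neutral conditions should give the aniline and leave the alkyne, the alkene and both silyl ethers untouched.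

**Step 20**
Reactants: 30 but-2-yn-1-ol; 31 ethyl 2-(triphenyl-λ5-phosphanylidene)propanoate
Product: 33 ethyl (E)-2-methylhex-2-en-4-ynoate, via but-2-ynal 32 (not isolated)
Conditions: MnO2, CH2Cl2, rt
Reagents that add atoms: none
Why: Tandem oxidation–Wittig reaction: MnO2 oxidises the propargylic alcohol to volatile but-2-ynal, which the stabilised ylide traps in situ to give the E trisubstituted enoate.

**Step 21**
Reactants: 33 enyne ester
Product: 34 (E)-2-methylhex-2-en-4-ynoic acid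
Conditions: LiOH, THF/MeOH/H2O, rt; aq. HCl
Reagents that add atoms: lithium hydroxide, [Li+].[OH-]
Why: Saponification of the ethyl ester gives the enyne acid.

**Step 22**
Reactants: 29 aniline; 34 enyne acid
Product: 36 seco-anilide (N-acyl derivative of 29 with 34; C7 O-TES and C15 O-TBS), via acid chloride 35 (not isolated)
Conditions: (COCl)2, DMF (cat.), CH2Cl2, 0 °C; then 29, pyridine, CH2Cl2, 0 °C to rt
Reagents that add atoms: none
Why: The acid chloride formed by Vilsmeier activation acylates the hindered, electron-rich aniline (Schotten–Baumann-type amide formation) to give the metathesis precursor.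

**Step 23**
Reactants: 36 seco-anilide
Product: 37 19-membered cyclic (2E)-2-en-4-ynamide (C7 O-TES, C15 O-TBS)
Conditions: Mo(≡C-C6H4-4-OMe)(OSiPh3)3 (hexavalent molybdenum, 15 mol %), 5 Å MS, toluene, 2 mM, 80 °C
Reagents that add atoms: none
Why: The molybdenum alkylidyne undergoes [2+2] cycloaddition with each methyl-capped alkyne of 36 to give molybdacyclobutadienes, whose cycloreversion first loads the chain onto the metal and then joins C4 to C5 with release of but-2-yne, which the 5 Å sieves absorb so that the equilibrium is drawn to the ring. The closest known reaction type is ring-closing alkyne metathesis of enyne–yne substrates with silanolate-ligated molybdenum alkylidynes, followed by Z-selective semi-reduction to macrocyclic E,Z-dienes. The one ring formed, the 19-membered lactam, closes end to end at C4≡C5, and a ring of this size holds the linear C3–C4≡C5–C6 unit without strain. No stereocentre is created, and C6, C7, C10, C11, C12, C14 and C15 are spectators. The step needs chemoselectivity for the two alkynes over the C2=C3 and C8=C9 alkenes, which the alkylidyne provides because it does not engage olefins, and it needs closure to beat oligomerisation, which high dilution and the reversibility of the metathesis secure; the anilide N–H and the silyl ethers are expected to be tolerated by this catalyst.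

**Step 24**
Reactants: 37 cyclic enynamide
Product: 38 macrocyclic (2E,4Z)-dienamide (C7 O-TES, C15 O-TBS)
Conditions: Zn(Cu/Ag) [Zn dust, Cu(OAc)2, AgNO3], MeOH/H2O, 45 °C
Reagents that add atoms: none
Why: Semi-reduction of the conjugated ring alkyne with zinc activated by copper and silver delivers both hydrogens to the same face (syn addition), which gives the 4Z alkene and leaves the C2=C3 and C8=C9 alkenes alone.

**Step 25**
Reactants: 38 bis-silyl ether
Product: 39 C7 alcohol (C15 O-TBS retained)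
Conditions: PPTS, MeOH/CH2Cl2, 0 °C
Reagents that add atoms: none
Why: Acid-catalysed methanolysis removes the triethylsilyl ether much faster than the more hindered TBS ether.

**Step 26**
Reactants: 39 C7 alcohol
Product: 41 C7 carbamate (OC(O)NH2; dimethoxyarene, C15 O-TBS), via N-trichloroacetyl carbamate 40 (not isolated)
Conditions: Cl3CC(O)NCO, CH2Cl2, 0 °C; then K2CO3, MeOH, 0 °C
Reagents that add atoms: trichloroacetyl isocyanate, O=C=NC(=O)C(Cl)(Cl)Cl
Why: Carbamoylation by the Kocovsky method: the alcohol adds to the acyl isocyanate and mild methanolysis removes the trichloroacetyl group, while the anilide N–H is too weakly nucleophilic to compete.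

**Step 27**
Reactants: 41 dimethoxyarene carbamate
Product: 42 para-quinone (C15 O-TBS)
Conditions: (NH4)2Ce(NO3)6, MeCN/H2O, 0 °C
Reagents that add atoms: water, O
Why: Oxidative demethylation of the para-dimethoxyarene with tetravalent cerium gives the para-quinone, with the two carbonyl oxygens coming from water.

**Step 28**
Reactants: 42 quinone TBS ether
Product: 43 CNP0557283.1
Conditions: HF·pyridine, pyridine, THF, 0 °C to rt
Reagents that add atoms: none
Why: Desilylation with buffered HF·pyridine removes the TBS ether without base, which the quinone and the carbamate would not tolerate.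

**Compound list**
1 | 2,5-dimethoxy-3-nitrobenzaldehyde | COc1cc(C=O)c(OC)c([N+](=O)[O-])c1 | starting material
2 | (1R,2S)-1-Ar-2-methylbut-3-en-1-yl bis(isopinocampheyl)borinate | C=C[C@H](C)[C@@H](OB([C@H]1C[C@H]2C[C@@H]([C@@H]1C)C2(C)C)[C@H]1C[C@H]2C[C@@H]([C@@H]1C)C2(C)C)c1cc(OC)cc([N+](=O)[O-])c1OC | intermediate
3 | (1R,2S)-1-(2,5-dimethoxy-3-nitrophenyl)-2-methylbut-3-en-1-ol | C=C[C@H](C)[C@@H](O)c1cc(OC)cc([N+](=O)[O-])c1OC | intermediate
4 | tert-butyl{[(1R,2S)-1-Ar-2-methylbut-3-en-1-yl]oxy}dimethylsilane | C=C[C@H](C)[C@@H](O[Si](C)(C)C(C)(C)C)c1cc(OC)cc([N+](=O)[O-])c1OC | intermediate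
5 | (S)-4-benzyloxazolidin-2-one | O=C1N[C@@H](Cc2ccccc2)CO1 | starting material
6 | acryloyl chloride | C=CC(=O)Cl | starting material
7 | lithium (S)-4-benzyl-2-oxooxazolidin-3-ide | [Li+].O=C1[N-][C@@H](Cc2ccccc2)CO1 | intermediate
8 | (S)-3-acryloyl-4-benzyloxazolidin-2-one | C=CC(=O)N1[C@@H](Cc2ccccc2)COC1=O | intermediate
9 | (S)-4-benzyl-3-[(2E,4S,5R)-5-(TBSO)-5-Ar-4-methylpent-2-enoyl]oxazolidin-2-one | O=C(/C=C/[C@H](C)[C@@H](O[Si](C)(C)C(C)(C)C)c1cc(OC)cc([N+](=O)[O-])c1OC)N1[C@@H](Cc2ccccc2)COC1=O | intermediate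
10 | (S)-4-benzyl-3-[(4S,5R)-5-(TBSO)-5-Ar-4-methylpentanoyl]oxazolidin-2-one | O=C(CC[C@H](C)[C@@H](O[Si](C)(C)C(C)(C)C)c1cc(OC)cc([N+](=O)[O-])c1OC)N1[C@@H](Cc2ccccc2)COC1=O | intermediate
11 | sodium (Z)-enolate of 10 | [Na+].[O-]/C(=C\C[C@H](C)[C@@H](O[Si](C)(C)C(C)(C)C)c1cc(OC)cc([N+](=O)[O-])c1OC)N1[C@@H](Cc2ccccc2)COC1=O | intermediate
12 | (S)-4-benzyl-3-[(2S,4S,5R)-5-(TBSO)-5-Ar-2-hydroxy-4-methylpentanoyl]oxazolidin-2-one | O=C([C@@H](O)C[C@H](C)[C@@H](O[Si](C)(C)C(C)(C)C)c1cc(OC)cc([N+](=O)[O-])c1OC)N1[C@@H](Cc2ccccc2)COC1=O | intermediate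
13 | (S)-4-benzyl-3-[(2S,4S,5R)-5-(TBSO)-5-Ar-2-methoxy-4-methylpentanoyl]oxazolidin-2-one | O=C([C@@H](OC)C[C@H](C)[C@@H](O[Si](C)(C)C(C)(C)C)c1cc(OC)cc([N+](=O)[O-])c1OC)N1[C@@H](Cc2ccccc2)COC1=O | intermediate
14 | (2S,4S,5R)-5-(TBSO)-5-Ar-2-methoxy-4-methylpentan-1-ol | OC[C@@H](OC)C[C@H](C)[C@@H](O[Si](C)(C)C(C)(C)C)c1cc(OC)cc([N+](=O)[O-])c1OC | intermediate
15 | (2S,4S,5R)-5-(TBSO)-5-Ar-2-methoxy-4-methylpentanal | O=C[C@@H](OC)C[C@H](C)[C@@H](O[Si](C)(C)C(C)(C)C)c1cc(OC)cc([N+](=O)[O-])c1OC | intermediate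
16 | bis(isopinocampheyl)borinate ester of 17 | C=C[C@H](C)[C@@H](OB([C@H]1C[C@H]2C[C@@H]([C@@H]1C)C2(C)C)[C@H]1C[C@H]2C[C@@H]([C@@H]1C)C2(C)C)[C@@H](OC)C[C@H](C)[C@@H](O[Si](C)(C)C(C)(C)C)c1cc(OC)cc([N+](=O)[O-])c1OC | intermediate
17 | (3S,4R,5S,7S,8R)-8-(TBSO)-8-Ar-5-methoxy-3,7-dimethyloct-1-en-4-ol | C=C[C@H](C)[C@@H](O)[C@@H](OC)C[C@H](C)[C@@H](O[Si](C)(C)C(C)(C)C)c1cc(OC)cc([N+](=O)[O-])c1OC | intermediate
18 | tert-butyl{[(1R,2S,4S,5R,6S)-1-Ar-4,5-dimethoxy-2,6-dimethyloct-7-en-1-yl]oxy}dimethylsilane | C=C[C@H](C)[C@@H](OC)[C@@H](OC)C[C@H](C)[C@@H](O[Si](C)(C)C(C)(C)C)c1cc(OC)cc([N+](=O)[O-])c1OC | intermediate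
19 | secondary ozonide of 18 (3-substituted 1,2,4-trioxolane, both epimers at the trioxolane carbon) | C1OOC(O1)[C@H](C)[C@@H](OC)[C@@H](OC)C[C@H](C)[C@@H](O[Si](C)(C)C(C)(C)C)c1cc(OC)cc([N+](=O)[O-])c1OC | intermediate
20 | (2R,3R,4S,6S,7R)-7-(TBSO)-7-Ar-3,4-dimethoxy-2,6-dimethylheptanal | O=C[C@H](C)[C@@H](OC)[C@@H](OC)C[C@H](C)[C@@H](O[Si](C)(C)C(C)(C)C)c1cc(OC)cc([N+](=O)[O-])c1OC | intermediate
21 | 2-(triphenyl-λ5-phosphanylidene)propanal | CC(C=O)=P(c1ccccc1)(c1ccccc1)c1ccccc1 | starting material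
22 | (2E,4S,5R,6S,8S,9R)-9-(TBSO)-9-Ar-5,6-dimethoxy-2,4,8-trimethylnon-2-enal | O=C/C(C)=C/[C@H](C)[C@@H](OC)[C@@H](OC)C[C@H](C)[C@@H](O[Si](C)(C)C(C)(C)C)c1cc(OC)cc([N+](=O)[O-])c1OC | intermediate
23 | pent-3-yn-2-one | CC#CC(C)=O | starting material
24 | (S)-pent-3-yn-2-ol | CC#C[C@H](C)O | intermediate
25 | (S)-pent-3-yn-2-yl methanesulfonate | CC#C[C@H](C)OS(C)(=O)=O | intermediate
26 | (M)-tributyl(penta-2,3-dien-2-yl)stannane | CCCC[Sn](CCCC)(CCCC)C(C)=[C@]=C([H])C | intermediate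
27 | (4S,5R,6E,8S,9R,10S,12S,13R)-13-(TBSO)-13-Ar-9,10-dimethoxy-4,6,8,12-tetramethyltridec-6-en-2-yn-5-ol | CC#C[C@H](C)[C@@H](O)/C(C)=C/[C@H](C)[C@@H](OC)[C@@H](OC)C[C@H](C)[C@@H](O[Si](C)(C)C(C)(C)C)c1cc(OC)cc([N+](=O)[O-])c1OC | intermediate
28 | triethylsilyl ether of 27 | CC#C[C@H](C)[C@@H](O[Si](CC)(CC)CC)/C(C)=C/[C@H](C)[C@@H](OC)[C@@H](OC)C[C@H](C)[C@@H](O[Si](C)(C)C(C)(C)C)c1cc(OC)cc([N+](=O)[O-])c1OC | intermediate
29 | aniline from 28 (3-amino-2,5-dimethoxyphenyl in place of Ar) | CC#C[C@H](C)[C@@H](O[Si](CC)(CC)CC)/C(C)=C/[C@H](C)[C@@H](OC)[C@@H](OC)C[C@H](C)[C@@H](O[Si](C)(C)C(C)(C)C)c1cc(OC)cc(N)c1OC | intermediate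
30 | but-2-yn-1-ol | CC#CCO | starting material
31 | ethyl 2-(triphenyl-λ5-phosphanylidene)propanoate | CCOC(=O)C(C)=P(c1ccccc1)(c1ccccc1)c1ccccc1 | starting material
32 | but-2-ynal | CC#CC=O | intermediate
33 | ethyl (E)-2-methylhex-2-en-4-ynoate | CCOC(=O)/C(C)=C/C#CC | intermediate
34 | (E)-2-methylhex-2-en-4-ynoic acid | OC(=O)/C(C)=C/C#CC | intermediate
35 | (E)-2-methylhex-2-en-4-ynoyl chloride | ClC(=O)/C(C)=C/C#CC | intermediate
36 | seco-anilide: N-(E)-2-methylhex-2-en-4-ynoyl derivative of 29 | CC#C[C@H](C)[C@@H](O[Si](CC)(CC)CC)/C(C)=C/[C@H](C)[C@@H](OC)[C@@H](OC)C[C@H](C)[C@@H](O[Si](C)(C)C(C)(C)C)c1cc(OC)cc(NC(=O)/C(C)=C/C#CC)c1OC | intermediate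
37 | 19-membered cyclic (2E)-2-en-4-ynamide, 7-O-TES, 15-O-TBS (6S,7R,10S,11R,12S,14S,15R) | CO[C@H]1[C@@H](OC)C[C@H](C)[C@@H](O[Si](C)(C)C(C)(C)C)c2cc(OC)cc(NC(=O)/C(C)=C/C#C[C@H](C)[C@@H](O[Si](CC)(CC)CC)/C(C)=C/[C@@H]1C)c2OC | intermediate
38 | macrocyclic (2E,4Z,8E)-dienamide, 7-O-TES, 15-O-TBS | CO[C@H]1[C@@H](OC)C[C@H](C)[C@@H](O[Si](C)(C)C(C)(C)C)c2cc(OC)cc(NC(=O)/C(C)=C/C=C\[C@H](C)[C@@H](O[Si](CC)(CC)CC)/C(C)=C/[C@@H]1C)c2OC | intermediate
39 | macrocyclic 7-ol, 15-O-TBS | CO[C@H]1[C@@H](OC)C[C@H](C)[C@@H](O[Si](C)(C)C(C)(C)C)c2cc(OC)cc(NC(=O)/C(C)=C/C=C\[C@H](C)[C@@H](O)/C(C)=C/[C@@H]1C)c2OC | intermediate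
40 | 7-O-[N-(trichloroacetyl)carbamoyl] macrocycle, 15-O-TBS | CO[C@H]1[C@@H](OC)C[C@H](C)[C@@H](O[Si](C)(C)C(C)(C)C)c2cc(OC)cc(NC(=O)/C(C)=C/C=C\[C@H](C)[C@@H](OC(=O)NC(=O)C(Cl)(Cl)Cl)/C(C)=C/[C@@H]1C)c2OC | intermediate
41 | 7-O-carbamoyl macrocycle, dimethoxyarene, 15-O-TBS | CO[C@H]1[C@@H](OC)C[C@H](C)[C@@H](O[Si](C)(C)C(C)(C)C)c2cc(OC)cc(NC(=O)/C(C)=C/C=C\[C@H](C)[C@@H](OC(N)=O)/C(C)=C/[C@@H]1C)c2OC | intermediate
42 | para-quinone, 15-O-TBS | CO[C@H]1[C@@H](OC)C[C@H](C)[C@@H](O[Si](C)(C)C(C)(C)C)C2=CC(=O)C=C(NC(=O)/C(C)=C/C=C\[C@H](C)[C@@H](OC(N)=O)/C(C)=C/[C@@H]1C)C2=O | intermediate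
43 | CNP0557283.1 (6S,7R,10S,11R,12S,14S,15R; 2E,4Z,8E) | CO[C@H]1[C@@H](OC)C[C@H](C)[C@@H](O)C2=CC(=O)C=C(NC(=O)/C(C)=C/C=C\[C@H](C)[C@@H](OC(N)=O)/C(C)=C/[C@@H]1C)C2=O | target

**Step count**
Total: 28 steps. Longest linear sequence: 22 steps (1, 2, 4–13, 17–19, 22–28). Side branches: step 3 (acrylimide), steps 14–16 (allenylstannane), steps 20–21 (enyne acid).

**Steps most likely to fail**

1. Step 23 (ring-closing alkyne metathesis). The alkylidyne may be deactivated by protonation from the anilide N–H or by chelation to the 2-en-4-ynamide, and intermolecular metathesis may lead to oligomers instead of the ring. Fallback, setting out from 28 (with ester 33) and returning at 37: the C4≡C5 bond is made intermolecularly before any N–H is present, and the ring is closed by amide formation. Alkyne cross-metathesis of 28 with an excess of 33 under the same Mo(≡C-C6H4-4-OMe)(OSiPh3)3 / 5 Å MS conditions should give ethyl (2E,6S,7R,8E,10S,11R,12S,14S,15R)-15-(TBSO)-15-Ar-11,12-dimethoxy-2,6,8,10,14-pentamethyl-7-(TESO)pentadeca-2,8-dien-4-ynoate F1. LiOH in THF/MeOH/H2O then gives the corresponding acid F2, and Zn/NH4Cl reduces the nitro group to give the amino acid F3. Slow addition of F3 to BOP-Cl and i-Pr2NEt in toluene at 85 °C under high dilution closes the 19-membered lactam to give 37.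

2. Step 17 (allenylstannane addition). The open transition state may give poor syn/anti or facial selectivity with the hindered 2-methyl enal, and the Lewis acid may cause loss of a silyl group. Fallback, setting out from 22 and returning at 28: an Evans syn-aldol of 22 with the dibutylboron enolate of (R)-4-benzyl-3-propionyloxazolidin-2-one (Bu2BOTf, Et3N, CH2Cl2, −78 to 0 °C) gives the (2R,3R)-aldol imide F4, with C6 and C7 set by the auxiliary through the closed transition state. TESOTf/2,6-lutidine gives the TES ether F5, LiBH4 removes the auxiliary to give the primary alcohol F6, and Dess–Martin oxidation gives the aldehyde F7. Ohira–Bestmann homologation (dimethyl (1-diazo-2-oxopropyl)phosphonate, K2CO3, MeOH) gives the terminal alkyne F8, and C-methylation with LiN(SiMe3)2 and MeOTf in THF at −78 °C gives 28.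

3. Step 4 (cross-metathesis). Metathesis at the allylically branched, β-silyloxy terminal alkene may be sluggish, and the acrylimide may homodimerise or polymerise. Fallback, setting out from 4 and returning at 9: ozonolysis of 4 (O3, CH2Cl2, −78 °C; PPh3) gives (2R,3R)-3-(TBSO)-3-Ar-2-methylpropanal F9. Separately, 5 is N-acylated with bromoacetyl bromide (n-BuLi, THF, −78 °C) to (S)-4-benzyl-3-(2-bromoacetyl)oxazolidin-2-one F10, which is heated with P(OEt)3 (Arbuzov reaction) to give (S)-4-benzyl-3-[2-(diethoxyphosphoryl)acetyl]oxazolidin-2-one F11. Horner–Wadsworth–Emmons olefination of F9 with F11 under Masamune–Roush conditions (LiCl, i-Pr2NEt, MeCN) gives the E enimide 9.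

**Further compounds**
F1 | step 23 | ethyl (2E,6S,7R,8E,10S,11R,12S,14S,15R)-15-(TBSO)-15-Ar-11,12-dimethoxy-2,6,8,10,14-pentamethyl-7-(TESO)pentadeca-2,8-dien-4-ynoate | CCOC(=O)/C(C)=C/C#C[C@H](C)[C@@H](O[Si](CC)(CC)CC)/C(C)=C/[C@H](C)[C@@H](OC)[C@@H](OC)C[C@H](C)[C@@H](O[Si](C)(C)C(C)(C)C)c1cc(OC)cc([N+](=O)[O-])c1OC
F2 | step 23 | carboxylic acid from F1 | OC(=O)/C(C)=C/C#C[C@H](C)[C@@H](O[Si](CC)(CC)CC)/C(C)=C/[C@H](C)[C@@H](OC)[C@@H](OC)C[C@H](C)[C@@H](O[Si](C)(C)C(C)(C)C)c1cc(OC)cc([N+](=O)[O-])c1OC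
F3 | step 23 | amino acid from F2 (NO2 reduced to NH2) | OC(=O)/C(C)=C/C#C[C@H](C)[C@@H](O[Si](CC)(CC)CC)/C(C)=C/[C@H](C)[C@@H](OC)[C@@H](OC)C[C@H](C)[C@@H](O[Si](C)(C)C(C)(C)C)c1cc(OC)cc(N)c1OC
F4 | step 17 | (R)-4-benzyl-3-[(2R,3R,4E,6S,7R,8S,10S,11R)-11-(TBSO)-11-Ar-3-hydroxy-7,8-dimethoxy-2,4,6,10-tetramethylundec-4-enoyl]oxazolidin-2-one | O=C([C@H](C)[C@@H](O)/C(C)=C/[C@H](C)[C@@H](OC)[C@@H](OC)C[C@H](C)[C@@H](O[Si](C)(C)C(C)(C)C)c1cc(OC)cc([N+](=O)[O-])c1OC)N1[C@H](Cc2ccccc2)COC1=O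
F5 | step 17 | 3-O-TES ether of F4 | O=C([C@H](C)[C@@H](O[Si](CC)(CC)CC)/C(C)=C/[C@H](C)[C@@H](OC)[C@@H](OC)C[C@H](C)[C@@H](O[Si](C)(C)C(C)(C)C)c1cc(OC)cc([N+](=O)[O-])c1OC)N1[C@H](Cc2ccccc2)COC1=O
F6 | step 17 | (2S,3R,4E,6S,7R,8S,10S,11R)-11-(TBSO)-11-Ar-7,8-dimethoxy-2,4,6,10-tetramethyl-3-(TESO)undec-4-en-1-ol | OC[C@H](C)[C@@H](O[Si](CC)(CC)CC)/C(C)=C/[C@H](C)[C@@H](OC)[C@@H](OC)C[C@H](C)[C@@H](O[Si](C)(C)C(C)(C)C)c1cc(OC)cc([N+](=O)[O-])c1OC
F7 | step 17 | (2R,3R,4E,6S,7R,8S,10S,11R)-11-(TBSO)-11-Ar-7,8-dimethoxy-2,4,6,10-tetramethyl-3-(TESO)undec-4-enal | O=C[C@H](C)[C@@H](O[Si](CC)(CC)CC)/C(C)=C/[C@H](C)[C@@H](OC)[C@@H](OC)C[C@H](C)[C@@H](O[Si](C)(C)C(C)(C)C)c1cc(OC)cc([N+](=O)[O-])c1OC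
F8 | step 17 | terminal alkyne (28 without the alkyne methyl cap) | C#C[C@H](C)[C@@H](O[Si](CC)(CC)CC)/C(C)=C/[C@H](C)[C@@H](OC)[C@@H](OC)C[C@H](C)[C@@H](O[Si](C)(C)C(C)(C)C)c1cc(OC)cc([N+](=O)[O-])c1OC
F9 | step 4 | (2R,3R)-3-(TBSO)-3-Ar-2-methylpropanal | O=C[C@H](C)[C@@H](O[Si](C)(C)C(C)(C)C)c1cc(OC)cc([N+](=O)[O-])c1OC
F10 | step 4 | (S)-4-benzyl-3-(2-bromoacetyl)oxazolidin-2-one | O=C(CBr)N1[C@@H](Cc2ccccc2)COC1=O
F11 | step 4 | (S)-4-benzyl-3-[2-(diethoxyphosphoryl)acetyl]oxazolidin-2-one | CCOP(=O)(OCC)CC(=O)N1[C@@H](Cc2ccccc2)COC1=O
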